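Which flask ends with the smallest share of target, and how much target can stand in it at 25 min?

| flask | substrate | reagent | free catalyst | remark | time |
|---|---|---|---|---|---|
| larch | 0.054 M | 0.31 equiv | 5 mol% | run made earlier |  |
| alder | 0.054 M | 2.4 equiv | 5 mol% | run made earlier |  |
| ash | 0.054 M | 1 equiv | 8.7 mol% | run made earlier |  |
| south-east | 0.10 M | 1.50 equiv | 5 mol% |  | 25 min |
| north-east | 0.15 M | 1.00 equiv | 20 mol% |  | 25 min |
| west | 0.080 M | 4.00 equiv | 5 mol% |  | 25 min |
| north-west | 0.020 M | 0.500 equiv | 5 mol% |  | 25 min |
| north | 0.054 M | 1.00 equiv | 5 mol% |  | 25 min |

| run | time / min | target / % | side product / % | substrate / % |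
|---|---|---|---|---|
| larch | 1.33 | 5.0 | 4.8 | 86.9 |
| larch | 3.00 | 6.2 | 16.3 | 74.0 |
| larch | 6.00 | 6.2 | 34.2 | 57.1 |
| larch | 10.0 | 3.1 | 48.9 | 45.3 |
| larch | 12.0 | 2.4 | 53.3 | 42.4 |
| larch | 20.0 | 1.6 | 60.0 | 36.5 |
| alder | 1.33 | 16.1 | 13.2 | 69.7 |
| alder | 2.50 | 21.9 | 32.4 | 44.7 |
| alder | 4.00 | 25.3 | 49.9 | 23.5 |
| alder | 6.00 | 28.6 | 62.7 | 9.6 |
| alder | 10.0 | 29.4 | 69.3 | 1.5 |
| alder | 20.0 | 29.0 | 71.1 | 0 |
| ash | 4.00 | 29.1 | 50.9 | 18.2 |
| ash | 8.00 | 33.5 | 64.0 | 0.8 |
| ash | 10.0 | 34.9 | 65.2 | 1.2 |
| ash | 15.0 | 33.5 | 65.5 | 0.1 |
| ash | 20.0 | 34.6 | 66.7 | 0 |

(readings scatter by 0.5 percentage points)

- all flasks from highest to lowest share of target in all that became target or side product, at 25 min (south-east / north-east / west / north-west / north)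
- the same order at 2.5 min (south-east / north-east / west / north-west / north)
- the share of target in all that became target or side product of the flask you put first, at 25 min
- the share of target in all that became target or side product of the flask you put last, at 25 min

- percentages count the substrate that a species holds: one side product counts as two
- the numbers in the tables scatter with a standard deviation of 0.5 percentage points

The reagent's books speak to the amount of target. Each target made costs one reagent, and the larch run suggests that side product costs none beyond that. At 20.0 min in larch, target plus side product divided by two comes to 31.6% of the substrate charged, against a charge of 0.31 equiv, so reagent is the limiting reagent there. Reagent spent is therefore target plus side product over two, while substrate spent is target plus side product. Subtracting the entries, substrate left minus target minus two times reagent left equals one minus two times the equivalents, in fractions of the substrate charged and apart from what sits on the catalyst. With no reagent counted as left, larch reads 34.9% where this asks 38.0%; its loading is 5 mol%.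

North-west is charged 0.500 equiv, so the right side is zero: with no reagent left, substrate equals target, and the two consume each other. Between 3.00 min and 6.00 min, larch gives the side-step constant, the rate of side product per substrate and per target, as 13.6 L mol⁻¹ min⁻¹, a reading. Target then falls with its own square, so the reciprocal of its fraction grows steadily with this constant times the substrate charge. Counted from the start, the fraction is one over constant, charge and time. For north-west at 25 min, this reckoning gives 14.7% target and a share, target over one minus target, of 17.3%. The earlier runs alder and ash hold more target at their last readings, 29.0% and 34.6%, than this reckoning gives for north-west; that sets north-west beside those two runs and gives it no place among the asked flasks.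

The forecast reasons that “Final share then follows first-step/second-step rate”. It gives north-east > west > south-east > north > north-west at 25 min and north-east > north-west > west > south-east > north at 2.5 min, with 78% first and 9% last, the last lower than the 17.3% reckoned here.

The flasks give north-east > west > south-east > north > north-west at 25 min and north-west > north-east > north > west > south-east at 2.5 min, with 57.1% first and 11.6% last.

    substrate + target → side product (k = 14.0 L mol⁻¹ min⁻¹)
    substrate + free catalyst ⇌ catalyst intermediate A (K = 120 L mol⁻¹, k = 120 L mol⁻¹ min⁻¹)
    reagent + catalyst intermediate A ⇌ catalyst intermediate B (K = 26.0 L mol⁻¹, k = 130 L mol⁻¹ min⁻¹)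
    catalyst intermediate B ⇌ by-product + catalyst intermediate C (K = 0.130 M, k = 56.0 min⁻¹)
    catalyst intermediate C → free catalyst + target (k = 330 min⁻¹)

In north-west at 25 min, the books are still open: 26.3% of the reagent remains and target stands at 7.66%, lower than the reckoned 14.7%. The substrate's half-life by the forward binding to free catalyst alone, 11 min at 7.09 min, is shorter than 25 min. At 250 min, with 0.974% of the reagent left, the constant gives 1.47% and the flask holds 1.36%. Charged at 0.080 M with the same equivalents and loading, the constant gives 3.68% target; that flask holds 4.46%, with 0.54% of its reagent left and a share of 4.69%.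

The numbers in the tables are simulated for substances that don't exist, and the scatter is random.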